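**Plan**
- Retrosynthesis: remove all O‑benzyl groups and three aryl C–Br bonds; cut C2–C3 of the terminal flavan unit (ring C) back through a flavan‑3‑one and a C2=C3 enol ether to an aryl ester on O1 plus an allyl group on C4a; cut both C4–C6 interflavan bonds.
- Forward: two benzylated, C8‑brominated epicatechin units are joined 4β→6; the dimer is activated again at C4 and arylated by an achiral 2‑allyl‑6‑bromophloroglucinol dibenzyl ether; ring C of the terminal unit is closed last.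
- Enabling feature: in the terminal unit C2 carries both O1 and the catechol ring, so it can enter as the carbonyl carbon of an aryl ester on O1; C3–C4 is a two‑carbon arm on C4a ortho to O1, so it can enter as an allyl group by Claisen rearrangement; a titanium‑mediated methylenation/ring‑closing metathesis then joins ester C=O and allyl CH= as C2=C3.
- Regiochemistry: bromine on C8 of every ring A leaves only C6 free, so each interflavan bond is 4→6.
- Stereochemistry: C2/C3 of the upper and middle units come from (−)‑epicatechin; both C4 centres arise by attack anti to 3‑OBn (4β, 3,4‑trans); C2/C3 of the terminal unit are set together by Ru‑catalysed hydrogenation of the flavan‑3‑one with dynamic kinetic resolution (2,3‑cis, 2R,3R).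

Key step: step 12

Assumption: the sense of induction in step 15 is assigned by analogy with the cis‑selective hydrogenation of 2‑arylcyclohexanones; if a model 2‑arylchroman‑3‑one shows the opposite sense, the mirror‑image catalyst is used and nothing else changes.

**Step 1**
Reactants: 1 (−)‑epicatechin
Product: 2 5,7,3',4'‑tetra‑O‑benzyl‑(−)‑epicatechin
Conditions: BnBr (4.4 equiv), K2CO3, DMF, 0 °C to rt
Reagents that add atoms: benzyl bromide, BrCc1ccccc1
Why: Williamson ether synthesis on the four phenols, which are far more acidic than the secondary 3‑OH, so carbonate base leaves that hydroxyl and both stereocentres untouched.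

**Step 2**
Reactants: 2 5,7,3',4'‑tetra‑O‑benzyl‑(−)‑epicatechin
Product: 3 3,5,7,3',4'‑penta‑O‑benzyl‑(−)‑epicatechin
Conditions: NaH, BnBr, Bu4NI (cat.), DMF, 0 °C to rt
Reagents that add atoms: benzyl bromide, BrCc1ccccc1
Why: Williamson etherification of the sodium alkoxide; the 3‑O‑benzyl group keeps this hydroxyl out of steps 12 to 14 and is removed in step 16.

**Step 3**
Reactants: 3 3,5,7,3',4'‑penta‑O‑benzyl‑(−)‑epicatechin
Product: 4 8‑bromo‑3,5,7,3',4'‑penta‑O‑benzylepicatechin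
Conditions: NBS (1.0 equiv), CH2Cl2, −78 °C to rt
Reagents that add atoms: N‑bromosuccinimide, O=C1CCC(=O)N1Br
Why: Electrophilic aromatic bromination at C8, the most reactive position of the phloroglucinol‑type ring A; the bromine blocks C8 so that later arylation must occur at C6, and it is removed in step 16.

**Step 4**
Reactants: 4 8‑bromo‑3,5,7,3',4'‑penta‑O‑benzylepicatechin
Product: 5 8‑bromo‑4β‑(2‑ethoxyethoxy)‑3,5,7,3',4'‑penta‑O‑benzylepicatechin (3,4‑trans)
Conditions: DDQ (2 equiv), 2‑ethoxyethanol (5 equiv), CH2Cl2, rt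
Reagents that add atoms: 2‑ethoxyethanol, CCOCCO
Why: DDQ benzylic oxidation: hydride is abstracted from C4 (activated by the three oxygens of ring A) and the cation is trapped by the alcohol anti to the 3‑OBn group, which should give the 4β ether as known for benzylated flavan‑3‑ols.

**Step 5**
Reactants: 5 8‑bromo‑4β‑(2‑ethoxyethoxy)‑penta‑O‑benzylepicatechin; 4 8‑bromo‑penta‑O‑benzylepicatechin (threefold excess, recovered)
Product: 6 [8‑bromo‑penta‑O‑benzylepicatechin]‑(4β→6)‑[8‑bromo‑penta‑O‑benzylepicatechin]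
Conditions: TMSOTf (0.2 equiv), CH2Cl2, −78 to −40 °C
Reagents that add atoms: none
Why: Lewis‑acid ionisation of the C4 ether and Friedel–Crafts arylation by ring A of 4, whose only free position is C6; attack anti to 3‑OBn sets the new C4 centre as 4β (3,4‑trans), and the excess of 4 suppresses self‑condensation of 5.

**Step 6**
Reactants: 6 bromo‑capped (4β→6) dimer
Product: 7 dimer 6 carrying a 4β‑(2‑ethoxyethoxy) group on C4 of its second (middle) unit
Conditions: DDQ (3 equiv), 2‑ethoxyethanol (10 equiv), CH2Cl2, rt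
Reagents that add atoms: 2‑ethoxyethanol, CCOCCO
Why: Same DDQ benzylic oxidation as step 4, directed to the only remaining flavan CH2 (C4 of the middle unit); the alcohol adds anti to 3‑OBn (4β).

**Step 7**
Reactants: 8 3,5‑bis(benzyloxy)phenol (commercial; otherwise one step from phloroglucinol)
Product: 9 2‑bromo‑3,5‑bis(benzyloxy)phenol
Conditions: NBS (1.0 equiv), i‑Pr2NH (0.1 equiv), CH2Cl2, −78 to 0 °C
Reagents that add atoms: N‑bromosuccinimide, O=C1CCC(=O)N1Br
Why: Amine‑mediated ortho‑selective bromination of a phenol; the two ortho positions are equivalent and the para position is flanked by two benzyloxy groups, so a single monobromide is expected.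

**Step 8**
Reactants: 9 2‑bromo‑3,5‑bis(benzyloxy)phenol
Product: 10 1‑(allyloxy)‑2‑bromo‑3,5‑bis(benzyloxy)benzene
Conditions: allyl bromide, K2CO3, acetone, reflux
Reagents that add atoms: allyl bromide, C=CCBr
Why: Williamson ether synthesis on the only hydroxyl.

**Step 9**
Reactants: 10 1‑(allyloxy)‑2‑bromo‑3,5‑bis(benzyloxy)benzene
Product: 11 2‑allyl‑6‑bromo‑3,5‑bis(benzyloxy)phenol
Conditions: N,N‑diethylaniline, 190 °C
Reagents that add atoms: none
Why: Aromatic Claisen rearrangement; the allyl group can only migrate to the one free ortho position, which places the future C4–C3 arm on the future C4a next to the future O1.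

**Step 10**
Reactants: 7 activated dimer; 11 2‑allyl‑6‑bromo‑3,5‑bis(benzyloxy)phenol (threefold excess)
Product: 12 dimer bearing a 4β‑[3‑allyl‑2,6‑bis(benzyloxy)‑5‑bromo‑4‑hydroxyphenyl] group on C4 of the middle unit
Conditions: TMSOTf (0.3 equiv), CH2Cl2, −78 to −30 °C
Reagents that add atoms: none
Why: Friedel–Crafts arylation of the middle‑unit C4 cation by the only unsubstituted ring carbon of 11 (para to the free OH, between the two OBn groups, the future C6); attack anti to 3‑OBn sets this C4 centre as 4β (3,4‑trans).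

**Step 11**
Reactants: 12 phenol adduct; 13 3,4‑bis(benzyloxy)benzoic acid
Product: 15 3,4‑bis(benzyloxy)benzoate ester of the phenol of 12, via O‑acylisourea 14 (not isolated)
Conditions: DCC, DMAP (cat.), CH2Cl2, rt
Reagents that add atoms: none
Why: Steglich esterification; the phenol is the only free hydroxyl, and the ester carbonyl carbon becomes C2 with ring B already attached.

**Step 12**
Reactants: 15 aryl ester
Product: 17 trimer skeleton whose terminal unit is an 8‑bromo‑5,7‑bis(benzyloxy)‑2‑[3,4‑bis(benzyloxy)phenyl]‑4H‑chromene (flav‑2‑ene) linked through C6, via acyclic enol ether 16 (not isolated)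
Conditions: Tebbe reagent Cp2Ti(μ‑Cl)(μ‑CH2)AlMe2 (4 equiv), pyridine (cat.), THF, 0 °C to rt, then reflux under high dilution
Reagents that add atoms: none
Why: The Tebbe reagent releases Cp2Ti=CH2, which methylenates the aryl ester carbonyl through an oxatitanacyclobutane to the 1‑arylvinyl aryl ether 16; on heating, the methylidene engages the monosubstituted allyl olefin and the resulting titanium alkylidene closes onto the enol ether C=CH2 through a titanacyclobutane, releasing ethene and forming the C2=C3 bond. The closest known reaction type is the tandem Tebbe methylenation/ring‑closing olefin metathesis of olefinic esters to six‑membered cyclic enol ethers, together with the stepwise methylenation/metathesis route to benzofurans and 4H‑chromenes. The ring closed is ring C of the terminal unit (O1–C2=C3–C4–C4a–C8a), six‑membered, formed by ring‑closing metathesis with both new sp2 carbons inside the ring. No stereocentre is created: C2 and C3 are left as the two ends of an enol ether so that both can be set together in steps 13 to 15. The step needs ring closure to win over simple methylenation and over intermolecular metathesis; this should be secured by the ortho relation of the allyl group on C4a to the ester on the C8a oxygen (six‑membered closure, high effective molarity) and by dilution. Benzyl ethers and aryl bromides are inert to titanium alkylidenes, and 15 has no free hydroxyl.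

**Step 13**
Reactants: 17 flav‑2‑ene
Product: 19 terminal‑unit 2,3‑trans‑flavan‑3‑ol (both diastereomers, 2R,3S and 2S,3R at the new ring), via C3‑alkylborane 18 (not isolated)
Conditions: BH3·THF, THF, 0 °C to rt; then NaOH aq, H2O2, 0 °C
Reagents that add atoms: hydrogen peroxide, OO
Why: Hydroboration–oxidation of the cyclic enol ether: boron adds to C3 (β to O1 and distal to the aryl group) and hydrogen to C2 in a syn fashion, so both products are 2,3‑trans; their configuration does not matter because both centres are reset in steps 14 and 15.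

**Step 14**
Reactants: 19 trans‑flavan‑3‑ol mixture
Product: 20 terminal‑unit flavan‑3‑one (C2 epimers)
Conditions: Dess–Martin periodinane, CH2Cl2, rt
Reagents that add atoms: none
Why: Dess–Martin oxidation of the only free hydroxyl, as known for benzylated catechin; C2–H becomes base‑labile, which step 15 uses.

**Step 15**
Reactants: 20 flavan‑3‑one
Product: 21 [8‑bromo‑penta‑O‑benzylepicatechin]‑(4β→6)‑[8‑bromo‑penta‑O‑benzylepicatechin]‑(4β→6)‑[8‑bromo‑5,7,3',4'‑tetra‑O‑benzylepicatechin]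
Conditions: H2 (20 atm), RuCl2[(S)‑xylbinap][(S)‑daipen] (2 mol %), KOtBu (0.3 equiv), i‑PrOH–toluene, rt
Reagents that add atoms: none
Why: Noyori asymmetric hydrogenation run as a dynamic kinetic resolution: KOtBu interconverts the C2 epimers through the enolate (C2–H is benzylic and α to both C=O and O1), and the chiral ruthenium hydride should reduce only the (2R) epimer from the face anti to the C2 aryl group, setting C3 as R and C2 as R (2,3‑cis), as known for 2‑aryl‑ and 2‑alkoxycyclohexanones.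

**Step 16**
Reactants: 21 protected trimer
Product: 22 epicatechin‑(4β→6)‑epicatechin‑(4β→6)‑epicatechin (target)
Conditions: H2 (1 atm), Pd(OH)2/C, Et3N (4 equiv), THF–MeOH–H2O, rt
Reagents that add atoms: none
Why: Hydrogenolysis of the fourteen benzyl ethers and hydrodebromination of the three aryl bromides; Et3N binds HBr so that the acid‑labile interflavan bonds survive, and no stereocentre is touched.

**Compound list**

1 | (−)‑epicatechin, (2R,3R) | Oc1cc(O)c2c(c1)O[C@H](c3ccc(O)c(O)c3)[C@H](O)C2 | starting material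

2 | 5,7,3',4'‑tetra‑O‑benzyl‑(−)‑epicatechin | O(Cc9ccccc9)c1cc(OCc9ccccc9)c2c(c1)O[C@H](c8ccc(OCc9ccccc9)c(OCc9ccccc9)c8)[C@H](O)C2 | intermediate

3 | 3,5,7,3',4'‑penta‑O‑benzyl‑(−)‑epicatechin | O(Cc9ccccc9)c1cc(OCc9ccccc9)c2c(c1)O[C@H](c8ccc(OCc9ccccc9)c(OCc9ccccc9)c8)[C@H](OCc9ccccc9)C2 | intermediate

4 | 8‑bromo‑3,5,7,3',4'‑penta‑O‑benzylepicatechin | O(Cc9ccccc9)c1cc(OCc9ccccc9)c2c(c1Br)O[C@H](c8ccc(OCc9ccccc9)c(OCc9ccccc9)c8)[C@H](OCc9ccccc9)C2 | intermediate

5 | 8‑bromo‑4β‑(2‑ethoxyethoxy)‑3,5,7,3',4'‑penta‑O‑benzylepicatechin (2,3‑cis, 3,4‑trans) | O(Cc9ccccc9)c1cc(OCc9ccccc9)c2c(c1Br)O[C@H](c8ccc(OCc9ccccc9)c(OCc9ccccc9)c8)[C@H](OCc9ccccc9)[C@H]2OCCOCC | intermediate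

6 | [8‑bromo‑penta‑O‑benzylepicatechin]‑(4β→6)‑[8‑bromo‑penta‑O‑benzylepicatechin] | O(Cc9ccccc9)c1cc(OCc9ccccc9)c2c(c1Br)O[C@H](c8ccc(OCc9ccccc9)c(OCc9ccccc9)c8)[C@H](OCc9ccccc9)[C@H]2c3c(OCc9ccccc9)c(Br)c4c(c3OCc9ccccc9)C[C@@H](OCc9ccccc9)[C@@H](c8ccc(OCc9ccccc9)c(OCc9ccccc9)c8)O4 | intermediate

7 | dimer 6 with a 4β‑(2‑ethoxyethoxy) group on C4 of the middle unit | O(Cc9ccccc9)c1cc(OCc9ccccc9)c2c(c1Br)O[C@H](c8ccc(OCc9ccccc9)c(OCc9ccccc9)c8)[C@H](OCc9ccccc9)[C@H]2c3c(OCc9ccccc9)c(Br)c4c(c3OCc9ccccc9)[C@H](OCCOCC)[C@@H](OCc9ccccc9)[C@@H](c8ccc(OCc9ccccc9)c(OCc9ccccc9)c8)O4 | intermediate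

8 | 3,5‑bis(benzyloxy)phenol | Oc1cc(OCc2ccccc2)cc(OCc2ccccc2)c1 | starting material

9 | 2‑bromo‑3,5‑bis(benzyloxy)phenol | Oc1cc(OCc2ccccc2)cc(OCc2ccccc2)c1Br | intermediate

10 | 1‑(allyloxy)‑2‑bromo‑3,5‑bis(benzyloxy)benzene | C=CCOc1cc(OCc2ccccc2)cc(OCc2ccccc2)c1Br | intermediate

11 | 2‑allyl‑6‑bromo‑3,5‑bis(benzyloxy)phenol | Oc1c(CC=C)c(OCc2ccccc2)cc(OCc2ccccc2)c1Br | intermediate

12 | dimer with a 4β‑[3‑allyl‑2,6‑bis(benzyloxy)‑5‑bromo‑4‑hydroxyphenyl] group on C4 of the middle unit | O(Cc9ccccc9)c1cc(OCc9ccccc9)c2c(c1Br)O[C@H](c8ccc(OCc9ccccc9)c(OCc9ccccc9)c8)[C@H](OCc9ccccc9)[C@H]2c3c(OCc9ccccc9)c(Br)c4c(c3OCc9ccccc9)[C@H](c5c(OCc9ccccc9)c(Br)c(O)c(c5OCc9ccccc9)CC=C)[C@@H](OCc9ccccc9)[C@@H](c8ccc(OCc9ccccc9)c(OCc9ccccc9)c8)O4 | intermediate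

13 | 3,4‑bis(benzyloxy)benzoic acid | OC(=O)c1ccc(OCc2ccccc2)c(OCc2ccccc2)c1 | starting material

14 | O‑acylisourea from 13 and DCC | O=C(OC(=NC1CCCCC1)NC1CCCCC1)c1ccc(OCc2ccccc2)c(OCc2ccccc2)c1 | intermediate

15 | 3,4‑bis(benzyloxy)benzoate ester of 12 | O(Cc9ccccc9)c1cc(OCc9ccccc9)c2c(c1Br)O[C@H](c8ccc(OCc9ccccc9)c(OCc9ccccc9)c8)[C@H](OCc9ccccc9)[C@H]2c3c(OCc9ccccc9)c(Br)c4c(c3OCc9ccccc9)[C@H](c5c(OCc9ccccc9)c(Br)c(OC(=O)c8ccc(OCc9ccccc9)c(OCc9ccccc9)c8)c(c5OCc9ccccc9)CC=C)[C@@H](OCc9ccccc9)[C@@H](c8ccc(OCc9ccccc9)c(OCc9ccccc9)c8)O4 | intermediate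

16 | 1‑[3,4‑bis(benzyloxy)phenyl]vinyl aryl ether from methylenation of 15 | O(Cc9ccccc9)c1cc(OCc9ccccc9)c2c(c1Br)O[C@H](c8ccc(OCc9ccccc9)c(OCc9ccccc9)c8)[C@H](OCc9ccccc9)[C@H]2c3c(OCc9ccccc9)c(Br)c4c(c3OCc9ccccc9)[C@H](c5c(OCc9ccccc9)c(Br)c(OC(=C)c8ccc(OCc9ccccc9)c(OCc9ccccc9)c8)c(c5OCc9ccccc9)CC=C)[C@@H](OCc9ccccc9)[C@@H](c8ccc(OCc9ccccc9)c(OCc9ccccc9)c8)O4 | intermediate

17 | trimer skeleton with terminal 4H‑chromene (C2=C3) unit | O(Cc9ccccc9)c1cc(OCc9ccccc9)c2c(c1Br)O[C@H](c8ccc(OCc9ccccc9)c(OCc9ccccc9)c8)[C@H](OCc9ccccc9)[C@H]2c3c(OCc9ccccc9)c(Br)c4c(c3OCc9ccccc9)[C@H](c5c(OCc9ccccc9)c(Br)c6c(c5OCc9ccccc9)CC=C(c8ccc(OCc9ccccc9)c(OCc9ccccc9)c8)O6)[C@@H](OCc9ccccc9)[C@@H](c8ccc(OCc9ccccc9)c(OCc9ccccc9)c8)O4 | intermediate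

18 | C3‑alkylborane of the terminal unit (2,3‑trans, both diastereomers; the two new centres are left open in the SMILES) | O(Cc9ccccc9)c1cc(OCc9ccccc9)c2c(c1Br)O[C@H](c8ccc(OCc9ccccc9)c(OCc9ccccc9)c8)[C@H](OCc9ccccc9)[C@H]2c3c(OCc9ccccc9)c(Br)c4c(c3OCc9ccccc9)[C@H](c5c(OCc9ccccc9)c(Br)c6c(c5OCc9ccccc9)CC(B)C(c8ccc(OCc9ccccc9)c(OCc9ccccc9)c8)O6)[C@@H](OCc9ccccc9)[C@@H](c8ccc(OCc9ccccc9)c(OCc9ccccc9)c8)O4 | intermediate

19 | terminal‑unit 2,3‑trans‑flavan‑3‑ol (both diastereomers, 2R,3S and 2S,3R; the two new centres are left open in the SMILES) | O(Cc9ccccc9)c1cc(OCc9ccccc9)c2c(c1Br)O[C@H](c8ccc(OCc9ccccc9)c(OCc9ccccc9)c8)[C@H](OCc9ccccc9)[C@H]2c3c(OCc9ccccc9)c(Br)c4c(c3OCc9ccccc9)[C@H](c5c(OCc9ccccc9)c(Br)c6c(c5OCc9ccccc9)CC(O)C(c8ccc(OCc9ccccc9)c(OCc9ccccc9)c8)O6)[C@@H](OCc9ccccc9)[C@@H](c8ccc(OCc9ccccc9)c(OCc9ccccc9)c8)O4 | intermediate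

20 | terminal‑unit flavan‑3‑one (C2 stereolabile, both epimers) | O(Cc9ccccc9)c1cc(OCc9ccccc9)c2c(c1Br)O[C@H](c8ccc(OCc9ccccc9)c(OCc9ccccc9)c8)[C@H](OCc9ccccc9)[C@H]2c3c(OCc9ccccc9)c(Br)c4c(c3OCc9ccccc9)[C@H](c5c(OCc9ccccc9)c(Br)c6c(c5OCc9ccccc9)CC(=O)C(c8ccc(OCc9ccccc9)c(OCc9ccccc9)c8)O6)[C@@H](OCc9ccccc9)[C@@H](c8ccc(OCc9ccccc9)c(OCc9ccccc9)c8)O4 | intermediate

21 | fully protected trimer, terminal unit (2R,3R) with free 3‑OH | O(Cc9ccccc9)c1cc(OCc9ccccc9)c2c(c1Br)O[C@H](c8ccc(OCc9ccccc9)c(OCc9ccccc9)c8)[C@H](OCc9ccccc9)[C@H]2c3c(OCc9ccccc9)c(Br)c4c(c3OCc9ccccc9)[C@H](c5c(OCc9ccccc9)c(Br)c6c(c5OCc9ccccc9)C[C@@H](O)[C@@H](c8ccc(OCc9ccccc9)c(OCc9ccccc9)c8)O6)[C@@H](OCc9ccccc9)[C@@H](c8ccc(OCc9ccccc9)c(OCc9ccccc9)c8)O4 | intermediate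

22 | epicatechin‑(4β→6)‑epicatechin‑(4β→6)‑epicatechin | Oc1cc(O)c2c(c1)O[C@H](c1ccc(O)c(O)c1)[C@H](O)[C@H]2c1c(O)cc2c(c1O)[C@H](c1c(O)cc3c(c1O)C[C@@H](O)[C@@H](c1ccc(O)c(O)c1)O3)[C@@H](O)[C@@H](c1ccc(O)c(O)c1)O2 | target

**Step count**
Total: 16 steps. Longest linear sequence: 13 steps (steps 1 to 6, then 10 to 16).

**Steps most likely to fail**

Step 12. The methylenation may stop at the acyclic enol ether, the titanium alkylidene may react between molecules instead of closing the ring, or the acid‑labile cyclic enol ether may hydrolyse on work‑up. The fallback gives up the late ring construction and uses a preformed terminal unit. It sets out from 7 (with 2 as the source of the nucleophile) and comes back at 21. Compound 2 is brominated at C8 (NBS, CH2Cl2, −78 °C) to 8‑bromo‑5,7,3',4'‑tetra‑O‑benzylepicatechin F1. Compound 7 is then coupled with excess F1 (TMSOTf, CH2Cl2, −78 °C); C6 is the only free ring A position, and attack anti to 3‑OBn should give 21 directly, so steps 10 to 15 are not needed.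

Step 15. Epimerisation at C2 may be slower than reduction, or the catalyst may discriminate the faces poorly, so that diastereomers at the terminal unit form. The fallback sets the two centres one after the other by reagent and substrate control. It sets out from 17 and comes back at 21. Hydroboration of 17 with monoisopinocampheylborane (from (+)‑α‑pinene), then H2O2/NaOH, should give the (2R,3S)‑trans alcohol F2. Dess–Martin oxidation without base gives the (2R)‑flavan‑3‑one F3. Reduction with LiBH(s‑Bu)3 in THF at −78 °C delivers hydride anti to the C2 aryl group, the known catechin‑to‑epicatechin inversion, and should give 21.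

Step 6. Hydride abstraction may occur at another benzylic site of the dimer (the diarylmethine C4 of the upper unit or a benzyl ether CH2), or the product may be oxidised further. The fallback installs the leaving group before the dimer is made, as a latent thioether. It sets out from 5 and comes back at 12. Compound 5 with 2,6‑dimethylbenzenethiol and BF3·OEt2 should give the 4β‑arylthio monomer F4. F4, whose C–S bond is inert to BF3·OEt2, is arylated at C6 by a second portion of 5 (BF3·OEt2, CH2Cl2, −78 °C) to the dimer F5 with the 4β‑arylthio group on the middle unit. F5 is then activated with thiophilic AgOTf in the presence of 11 to give 12.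

**Further compounds**

F1 | step 12 | 8‑bromo‑5,7,3',4'‑tetra‑O‑benzylepicatechin | O(Cc9ccccc9)c1cc(OCc9ccccc9)c2c(c1Br)O[C@H](c8ccc(OCc9ccccc9)c(OCc9ccccc9)c8)[C@H](O)C2

F2 | step 15 | protected trimer with (2R,3S)‑trans terminal flavan‑3‑ol | O(Cc9ccccc9)c1cc(OCc9ccccc9)c2c(c1Br)O[C@H](c8ccc(OCc9ccccc9)c(OCc9ccccc9)c8)[C@H](OCc9ccccc9)[C@H]2c3c(OCc9ccccc9)c(Br)c4c(c3OCc9ccccc9)[C@H](c5c(OCc9ccccc9)c(Br)c6c(c5OCc9ccccc9)C[C@H](O)[C@@H](c8ccc(OCc9ccccc9)c(OCc9ccccc9)c8)O6)[C@@H](OCc9ccccc9)[C@@H](c8ccc(OCc9ccccc9)c(OCc9ccccc9)c8)O4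

F3 | step 15 | protected trimer with (2R) terminal flavan‑3‑one | O(Cc9ccccc9)c1cc(OCc9ccccc9)c2c(c1Br)O[C@H](c8ccc(OCc9ccccc9)c(OCc9ccccc9)c8)[C@H](OCc9ccccc9)[C@H]2c3c(OCc9ccccc9)c(Br)c4c(c3OCc9ccccc9)[C@H](c5c(OCc9ccccc9)c(Br)c6c(c5OCc9ccccc9)CC(=O)[C@@H](c8ccc(OCc9ccccc9)c(OCc9ccccc9)c8)O6)[C@@H](OCc9ccccc9)[C@@H](c8ccc(OCc9ccccc9)c(OCc9ccccc9)c8)O4

F4 | step 6 | 8‑bromo‑4β‑(2,6‑dimethylphenylthio)‑3,5,7,3',4'‑penta‑O‑benzylepicatechin | O(Cc9ccccc9)c1cc(OCc9ccccc9)c2c(c1Br)O[C@H](c8ccc(OCc9ccccc9)c(OCc9ccccc9)c8)[C@H](OCc9ccccc9)[C@H]2Sc3c(C)cccc3C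

F5 | step 6 | dimer 6 with a 4β‑(2,6‑dimethylphenylthio) group on C4 of the middle unit | O(Cc9ccccc9)c1cc(OCc9ccccc9)c2c(c1Br)O[C@H](c8ccc(OCc9ccccc9)c(OCc9ccccc9)c8)[C@H](OCc9ccccc9)[C@H]2c3c(OCc9ccccc9)c(Br)c4c(c3OCc9ccccc9)[C@H](Sc5c(C)cccc5C)[C@@H](OCc9ccccc9)[C@@H](c8ccc(OCc9ccccc9)c(OCc9ccccc9)c8)O4
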